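**Retrosynthetic overview**

1. Target ⇒ (loss of CO2, then aromatization of ring A, both read backwards) a 5-oxo-5,6,7,8-tetrahydro-2H-chromene-6-carboxylate: ring A is carried as a cyclohexane-1,3-dione and aromatized late, with a temporary CO2Me on C6, the ring A carbon that bears only H in the target.
2. Key disconnection: the pyran ring (bonds C4–C4a and O1–C2) ⇒ ring A dione ester + 3-methylbut-2-enal, by Knoevenagel condensation and oxa-6π electrocyclization, the laboratory form of the quinone-methide closure assumed for chromene biosynthesis.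
3. Enabling feature: C4a lies between the two oxygen-bearing carbons C5 and C8a of ring A (the central carbon of a 1,3-dione), and C4=C3–C2(CH3)2–O1 is a prenal unit attached there as a 1-oxatriene. The C6 ester holds the C5 carbonyl as a chelated β-keto ester, so only the C8a oxygen, next to the prenylated C8, closes the ring.
4. Ring A ⇒ open-chain α-prenyl enone + dimethyl malonate (Michael/Dieckmann), which places C8-prenyl, C7-arylethyl and C6-ester by construction; the enone ⇒ Horner–Wadsworth–Emmons reaction of an α-prenyl β-ketophosphonate with 3-(4-hydroxyphenyl)propanal.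
5. Order of rings: phenol ring (bought) → carbocyclic ring A (step 3) → pyran ring (step 4, last ring closed); then aromatization (step 5) and removal of the ester carbon as CO2 (step 6).

Key step: step 4

Assumption: 3-(4-hydroxyphenyl)propanal is taken as purchasable and its phenol is carried unprotected; locants C2–C8a in the text are those of the 2H-chromene of the target, which has no stereocentre.

**Step 1**
Reactants: 1 dimethyl (2-oxopropyl)phosphonate; 2 1-bromo-3-methylbut-2-ene (prenyl bromide)
Product: 3 dimethyl (6-methyl-2-oxohept-5-en-3-yl)phosphonate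
Conditions: NaH (1.0 equiv), THF, 0 °C; then 2, 0 °C to rt
Reagents that add atoms: 1-bromo-3-methylbut-2-ene (compound 2), CC(C)=CCBr
Why: C-alkylation of a β-ketophosphonate enolate by SN2 displacement at the primary allylic bromide should occur at the carbon between P=O and C=O, the only site deprotonated by one equivalent of base; the new stereocentre is racemic and disappears in step 2.

**Step 2**
Reactants: 3 dimethyl (6-methyl-2-oxohept-5-en-3-yl)phosphonate; 4 3-(4-hydroxyphenyl)propanal
Product: 5 (E)-6-(4-hydroxyphenyl)-3-(3-methylbut-2-en-1-yl)hex-3-en-2-one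
Conditions: Ba(OH)2·8H2O, THF/H2O (40:1), rt
Reagents that add atoms: 3-(4-hydroxyphenyl)propanal (compound 4), O=CCCc1ccc(O)cc1
Why: Horner–Wadsworth–Emmons olefination under a mild heterogeneous base should spare the enolizable aldehyde and hold the phenol only as its phenoxide; the E isomer is expected, but the geometry is of no consequence because both alkene carbons become sp3 in step 3.

**Step 3**
Reactants: 5 (E)-6-(4-hydroxyphenyl)-3-(3-methylbut-2-en-1-yl)hex-3-en-2-one; 6 dimethyl malonate
Product: 8 methyl 6-[2-(4-hydroxyphenyl)ethyl]-5-(3-methylbut-2-en-1-yl)-2,4-dioxocyclohexane-1-carboxylate, via Michael adduct 7 (not isolated)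
Conditions: NaOMe (2.5 equiv), MeOH, reflux; then aq. HCl, 0 °C
Reagents that add atoms: dimethyl malonate (compound 6), COC(=O)CC(=O)OC
Why: Michael addition followed by Dieckmann-type (intramolecular Claisen) condensation: the malonate anion adds to the enone β-carbon, the methyl ketone enolate of 7 attacks one ester to close the only accessible six-membered ring, and formation of the stabilized 1,3-dione enolate drives the sequence, so prenyl, arylethyl and ester end up on three neighbouring ring carbons by construction; the three stereocentres form without control and are all erased in step 5.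

**Step 4**
Reactants: 8 methyl 6-[2-(4-hydroxyphenyl)ethyl]-5-(3-methylbut-2-en-1-yl)-2,4-dioxocyclohexane-1-carboxylate; 9 3-methylbut-2-enal
Product: 11 methyl 7-[2-(4-hydroxyphenyl)ethyl]-2,2-dimethyl-8-(3-methylbut-2-en-1-yl)-5-oxo-5,6,7,8-tetrahydro-2H-chromene-6-carboxylate, via 1-oxatriene 10 (not isolated)
Conditions: ethylenediammonium diacetate (20 mol %), toluene, 80 °C
Reagents that add atoms: 3-methylbut-2-enal (compound 9), CC(C)=CC=O
Why: The ammonium acetate converts 9 into its iminium ion, the CH2 between the two ketone carbonyls of 8 adds in a Knoevenagel condensation, and loss of the amine gives the 2-alkylidene-1,3-dione 10, a 1-oxatriene. A thermal disrotatory oxa-6π electrocyclization then joins a carbonyl oxygen to the CMe2 terminus and closes the pyran ring (C4–C4a bond first, O1–C2 bond last). The closest known reaction type is the formal (3+3) annulation of cyclohexane-1,3-diones with α,β-unsaturated aldehydes. No new stereocentre arises, since C2 carries two methyl groups, and the three ring A stereocentres stay uncontrolled until they are erased in step 5. The step needs regioselectivity between the two carbonyl oxygens, and the ester secures it: the carbonyl next to the CH(CO2Me) carbon enolizes toward it as a hydrogen-bonded β-keto ester enol and is withdrawn from the oxatriene, and because the electrocyclization is reversible the mixture should settle on the isomer that keeps this chelated, conjugated β-keto ester, with the pyran oxygen on the carbon next to the prenylated one. Site selectivity of the condensation follows from the fact that only the CH2 between the ketones has two acidic hydrogens, whereas the ester-bearing CH cannot form an alkylidene.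

**Step 5**
Reactants: 11 methyl 7-[2-(4-hydroxyphenyl)ethyl]-2,2-dimethyl-8-(3-methylbut-2-en-1-yl)-5-oxo-5,6,7,8-tetrahydro-2H-chromene-6-carboxylate
Product: 12 methyl 5-hydroxy-7-[2-(4-hydroxyphenyl)ethyl]-2,2-dimethyl-8-(3-methylbut-2-en-1-yl)-2H-chromene-6-carboxylate
Conditions: DDQ (1.05 equiv), toluene, 0 °C to rt
Reagents that add atoms: none
Why: Quinone dehydrogenation of a cyclohexa-1,3-diene: the chelated dienol tautomer of 11 should lose hydride from C7–H to a cation stabilized by both ring oxygens and then the C8 proton, which aromatizes ring A; the prenyl CH2 sits on an sp3 carbon at that moment and its neighbouring oxygen is already locked in the pyran ring, so it can be neither dehydrogenated nor cyclized, and one equivalent at low temperature should be consumed by the dihydroarene before the para-alkylphenol of the side chain reacts.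

**Step 6**
Reactants: 12 methyl 5-hydroxy-7-[2-(4-hydroxyphenyl)ethyl]-2,2-dimethyl-8-(3-methylbut-2-en-1-yl)-2H-chromene-6-carboxylate
Product: 14 target 7-[2-(4-hydroxyphenyl)ethyl]-2,2-dimethyl-8-(3-methylbut-2-en-1-yl)-2H-chromen-5-ol, via carboxylic acid 13 (not isolated)
Conditions: KOH, EtOH/H2O, 90 °C, Ar; then AcOH to pH 5, 90 °C
Reagents that add atoms: none
Why: Saponification followed by protodecarboxylation: hydroxide cleaves the chelated ester, and after acidification the electron-rich ring of the 2-hydroxy-4-alkoxy-6-alkylbenzoic acid 13 should be protonated at the carboxyl-bearing carbon and lose CO2 on gentle heating, as acids of this substitution pattern do, which delivers the target without any protecting-group step.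

**Compound list**

1 | dimethyl (2-oxopropyl)phosphonate | CC(=O)CP(=O)(OC)OC | starting material
2 | 1-bromo-3-methylbut-2-ene (prenyl bromide) | CC(C)=CCBr | starting material
3 | dimethyl (6-methyl-2-oxohept-5-en-3-yl)phosphonate (racemic) | CC(=O)C(CC=C(C)C)P(=O)(OC)OC | intermediate
4 | 3-(4-hydroxyphenyl)propanal | O=CCCc1ccc(O)cc1 | starting material
5 | (E)-6-(4-hydroxyphenyl)-3-(3-methylbut-2-en-1-yl)hex-3-en-2-one | CC(=O)/C(CC=C(C)C)=C/CCc1ccc(O)cc1 | intermediate
6 | dimethyl malonate | COC(=O)CC(=O)OC | starting material
7 | dimethyl 2-[4-acetyl-1-(4-hydroxyphenyl)-7-methyloct-6-en-3-yl]propanedioate (Michael adduct, diastereomer mixture, formed in the flask) | COC(=O)C(C(=O)OC)C(CCc1ccc(O)cc1)C(CC=C(C)C)C(C)=O | intermediate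
8 | methyl 6-[2-(4-hydroxyphenyl)ethyl]-5-(3-methylbut-2-en-1-yl)-2,4-dioxocyclohexane-1-carboxylate (mixture of diastereomers and enol tautomers) | COC(=O)C1C(=O)CC(=O)C(CC=C(C)C)C1CCc1ccc(O)cc1 | intermediate
9 | 3-methylbut-2-enal | CC(C)=CC=O | starting material
10 | methyl 6-[2-(4-hydroxyphenyl)ethyl]-3-(3-methylbut-2-en-1-ylidene)-5-(3-methylbut-2-en-1-yl)-2,4-dioxocyclohexane-1-carboxylate (1-oxatriene, formed in the flask) | COC(=O)C1C(=O)C(=CC=C(C)C)C(=O)C(CC=C(C)C)C1CCc1ccc(O)cc1 | intermediate
11 | methyl 7-[2-(4-hydroxyphenyl)ethyl]-2,2-dimethyl-8-(3-methylbut-2-en-1-yl)-5-oxo-5,6,7,8-tetrahydro-2H-chromene-6-carboxylate (mixture of diastereomers, keto and enol forms) | COC(=O)C1C(=O)C2=C(OC(C)(C)C=C2)C(CC=C(C)C)C1CCc1ccc(O)cc1 | intermediate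
12 | methyl 5-hydroxy-7-[2-(4-hydroxyphenyl)ethyl]-2,2-dimethyl-8-(3-methylbut-2-en-1-yl)-2H-chromene-6-carboxylate | COC(=O)c1c(O)c2C=CC(C)(C)Oc2c(CC=C(C)C)c1CCc1ccc(O)cc1 | intermediate
13 | 5-hydroxy-7-[2-(4-hydroxyphenyl)ethyl]-2,2-dimethyl-8-(3-methylbut-2-en-1-yl)-2H-chromene-6-carboxylic acid (formed in the flask) | OC(=O)c1c(O)c2C=CC(C)(C)Oc2c(CC=C(C)C)c1CCc1ccc(O)cc1 | intermediate
14 | 7-[2-(4-hydroxyphenyl)ethyl]-2,2-dimethyl-8-(3-methylbut-2-en-1-yl)-2H-chromen-5-ol | CC(C)=CCc1c(CCc2ccc(O)cc2)cc(O)c2c1OC(C)(C)C=C2 | target

**Step count**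

Total step count: 6. Longest linear sequence: 6 steps (1 → 3 → 5 → 8 → 11 → 12 → 14).

**Steps most likely to fail**

Step 4. The electrocyclization may close through the carbonyl oxygen next to the ester-bearing carbon, or through both oxygens, if the chelated enol does not steer it. The fallback sets out from 8 and aromatizes ring A before the pyran is made. Lithium diisopropylamide (3.3 equiv, THF, −78 °C) should give the trianion of 8, whose most basic carbon, the ester-bearing CH, is selenenylated by PhSeBr to the α-phenylselanyl dione ester F1. H2O2 (pyridine, CH2Cl2, 0 °C) oxidizes it to the selenoxide F2, which can only eliminate into the ring and, after enolization, gives the β-resorcylate F3. F3, 3-methylbut-2-enal (9) and ethylenediammonium diacetate in refluxing toluene then undergo the same Knoevenagel/oxa-6π annulation on the aromatic ring. The only free ring carbon lies between the two hydroxyls and the ester-chelated hydroxyl is inert, so the pyran must close through the other oxygen and 12 forms directly. The route is rejoined at 12 and step 5 is skipped.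

Step 5. The quinone may over-oxidize the substrate, by benzylic dehydrogenation of the 4-hydroxyphenethyl unit or by hydride abstraction at the prenyl CH2 para to the new phenol. The fallback sets out from 11 and avoids hydride abstraction altogether. NaH (2.1 equiv, THF, 0 °C) and then PhSeCl at −78 °C should give the 6-phenylselanyl β-keto ester F4. H2O2 with pyridine (CH2Cl2, 0 °C) gives the selenoxide F5, whose syn-elimination can only take the C7 hydrogen, and enolization of the resulting cyclohexadienone gives 12, where the route is rejoined.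

Step 3. Conjugate addition to the α-branched enone may be slow, so that retro-aldol cleavage and deconjugation of 5 under methoxide compete. The fallback exchanges the roles of donor and acceptor and sets out from 4. Knoevenagel condensation of 4 with dimethyl malonate (6) (piperidinium acetate, benzene, reflux, water removal) gives the alkylidene malonate F6. Commercial 6-methylhept-5-en-2-one F7 is converted to its thermodynamic trimethylsilyl enol ether F8 (Me3SiCl, NaI, Et3N, MeCN). Mukaiyama–Michael addition of F8 to F6 (TiCl4, CH2Cl2, −78 °C, excess F8 to cover the phenol) should give, after aqueous work-up, the keto diester 7, now isolated, which NaOMe in MeOH cyclizes to 8. The route is rejoined at 8, and steps 1 and 2 are then not needed.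

**Further compounds**

F1 | step 4 | methyl 6-[2-(4-hydroxyphenyl)ethyl]-5-(3-methylbut-2-en-1-yl)-2,4-dioxo-1-(phenylselanyl)cyclohexane-1-carboxylate | COC(=O)C1([Se]c2ccccc2)C(=O)CC(=O)C(CC=C(C)C)C1CCc1ccc(O)cc1
F2 | step 4 | methyl 1-(benzeneseleninyl)-6-[2-(4-hydroxyphenyl)ethyl]-5-(3-methylbut-2-en-1-yl)-2,4-dioxocyclohexane-1-carboxylate | COC(=O)C1([Se](=O)c2ccccc2)C(=O)CC(=O)C(CC=C(C)C)C1CCc1ccc(O)cc1
F3 | step 4 | methyl 4,6-dihydroxy-2-[2-(4-hydroxyphenyl)ethyl]-3-(3-methylbut-2-en-1-yl)benzoate | COC(=O)c1c(O)cc(O)c(CC=C(C)C)c1CCc1ccc(O)cc1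
F4 | step 5 | methyl 7-[2-(4-hydroxyphenyl)ethyl]-2,2-dimethyl-8-(3-methylbut-2-en-1-yl)-5-oxo-6-(phenylselanyl)-5,6,7,8-tetrahydro-2H-chromene-6-carboxylate | COC(=O)C1([Se]c2ccccc2)C(=O)C2=C(OC(C)(C)C=C2)C(CC=C(C)C)C1CCc1ccc(O)cc1
F5 | step 5 | methyl 6-(benzeneseleninyl)-7-[2-(4-hydroxyphenyl)ethyl]-2,2-dimethyl-8-(3-methylbut-2-en-1-yl)-5-oxo-5,6,7,8-tetrahydro-2H-chromene-6-carboxylate | COC(=O)C1([Se](=O)c2ccccc2)C(=O)C2=C(OC(C)(C)C=C2)C(CC=C(C)C)C1CCc1ccc(O)cc1
F6 | step 3 | dimethyl 2-[3-(4-hydroxyphenyl)propylidene]propanedioate | COC(=O)C(=CCCc1ccc(O)cc1)C(=O)OC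
F7 | step 3 | 6-methylhept-5-en-2-one (purchased) | CC(=O)CCC=C(C)C
F8 | step 3 | (Z)-trimethyl[(6-methylhepta-2,5-dien-2-yl)oxy]silane | C/C(O[Si](C)(C)C)=C/CC=C(C)C
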